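The target is an unbranched C1–C11 tether joining the acylphloroglucinol ring A (at the C1 ketone) to the phenol ring B (at C11). Its inner run C3–C10 consists of eight unfunctionalised carbons, exactly the ring atoms of cis-cyclooctene. The plan therefore disconnects C2=C3 and C10=C11 of a dienone. One ruthenium-catalysed ring-opening cross-metathesis opens the carbocycle, capping one terminus with a fully O-benzylated ring A vinyl ketone (C1, C2) and the other with an O-protected 2-vinylphenol (C11, ring B). Both skeletal bonds thus arise in one flask from three simple alkenes, and a single hydrogenation then saturates both alkenes and frees all four phenols.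

Key step: step 5

Design remarks (C1 = ketone carbon, C11 = benzylic carbon on ring B; the target has no stereocentre and the route closes no ring):
- **Stoichiometry of the key step.**
  - An enone-capped terminus is practically dead to further metathesis. The vinyl terminus left at the far end is the most reactive alkene in the flask, so surplus vinyl ketone would cap both ends of the same C8 unit.
  - The vinyl ketone is therefore the limiting partner and cyclooctene is used in excess. On statistical grounds most enone caps then sit on a C8 unit whose other terminus is still open.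
  - The surplus oligo-octenylene backbone stays metathesis-active and is cut later by the styrene.
- **Order of addition.** The styrene is added only when the vinyl ketone has been consumed, because the two would otherwise couple directly to a chalcone.
- **Ring B protecting group.**
  - An ortho alkyl or benzyl ether oxygen would bind ruthenium in the derived benzylidene through a five-membered chelate of the Hoveyda type. With the styrene in large excess over the metal, this would hold the catalyst in a slowly initiating state.
  - A benzyl carbonate has a poorly donating oxygen and is removed in the same hydrogenolysis as the benzyl ethers, so no step is added.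
- **Ring A protection.** All three hydroxyls are masked, because a free ortho OH would add to the enone and close a chromanone.
- **Abbreviation.** H2IMes = 1,3-dimesitylimidazolidin-2-ylidene.
- **Assumption.** The commercial monohydrate of the trihydroxyacetophenone is dried (toluene azeotrope) before step 1.

Step 1
Reactants: 1 2',4',6'-trihydroxyacetophenone
Product: 2 1-[2,4,6-tris(benzyloxy)phenyl]ethan-1-one
Conditions: BnBr (3.6 equiv), K2CO3 (5 equiv), DMF, 70 °C
Reagents that add atoms: benzyl bromide, BrCc1ccccc1
Why: Williamson ether synthesis: the acyl group tempers the carbon nucleophilicity of the phloroglucinol ring so that O-alkylation should dominate in DMF, heat and excess halide also alkylate the two hydrogen-bonded ortho hydroxyls, and complete masking is required because a free ortho OH would later close onto the enone by oxa-Michael addition.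

Step 2
Reactants: 2 1-[2,4,6-tris(benzyloxy)phenyl]ethan-1-one
Product: 4 1-[2,4,6-tris(benzyloxy)phenyl]prop-2-en-1-one, via Mannich base 3 (not isolated)
Conditions: (CH2O)n (4 equiv, two portions), iPr2NH·CF3CO2H (1 equiv), CF3CO2H (10 mol%), BHT (trace), THF, reflux
Reagents that add atoms: paraformaldehyde (as formaldehyde), C=O
Why: Mannich condensation followed by in situ E1cB loss of the amine (direct alpha-methylenation of an aryl methyl ketone): the CH3 group is the only enolisable site, the bulky diisopropylamine is a good leaving group and a poor Michael donor so that 3 collapses to 4, and the buffered medium leaves the benzyl ethers alone.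

Step 3
Reactants: 5 salicylaldehyde
Product: 6 2-vinylphenol
Conditions: MePPh3Br (1.5 equiv), KOtBu (2.6 equiv), THF, 0 °C to rt; then aq NH4Cl
Reagents that add atoms: methyltriphenylphosphonium bromide, C[P+](c1ccccc1)(c1ccccc1)c1ccccc1.[Br-]
Why: Wittig methylenation: the extra base stores the phenol as its potassium salt, the unstabilised ylide still adds to the less electrophilic phenoxide aldehyde, and the mild NH4Cl quench returns the acid-sensitive vinylphenol.

Step 4
Reactants: 6 2-vinylphenol
Product: 7 benzyl 2-vinylphenyl carbonate
Conditions: BnOCOCl (1.2 equiv), Et3N (1.5 equiv), CH2Cl2, 0 °C to rt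
Reagents that add atoms: benzyl chloroformate, O=C(Cl)OCc1ccccc1
Why: O-acylation of a phenol with a chloroformate under amine base: the reaction is fast at 0 °C, leaves the styrene untouched, and installs a group whose oxygen lone pair is tied up in the carbonate and which is hydrogenolysed like a benzyl ether.

Step 5
Reactants: 4 1-[2,4,6-tris(benzyloxy)phenyl]prop-2-en-1-one; 8 cis-cyclooctene; 7 benzyl 2-vinylphenyl carbonate
Product: 10 benzyl 2-{(1E,9E)-11-oxo-11-[2,4,6-tris(benzyloxy)phenyl]undeca-1,9-dien-1-yl}phenyl carbonate, via enone-capped diene 9 (not isolated)
Conditions: first 4 (1 equiv), 8 (2 equiv), second-generation Hoveyda–Grubbs catalyst RuCl2(H2IMes)(=CH-C6H4-2-OiPr) (2.5 mol%), 2,6-dichloro-1,4-benzoquinone (10 mol%), CH2Cl2 (0.1 M in 4), 40 °C, until 4 is consumed; then 7 (6 equiv), same catalyst (2.5 mol%), 40 °C, Ar sparge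
Reagents that add atoms: none
Why: Proposed new method: a ruthenium alkylidene adds to strained 8 by (2+2) cycloaddition and cycloreversion, and the ring-opened alkylidene, or one regenerated from the equilibrating oligo-octenylene backbone, is trapped by the electron-poor, non-homodimerising vinyl ketone 4, which fixes the E C2=C3 enone of 9 as an end that hardly re-enters metathesis. In the second stage the benzylidene derived from 7 cuts the terminal or internal C=C bond at C10, so that 9 and its longer homologues should converge on 10 while loss of ethylene and conjugation with ring B pull the equilibria. The closest known reactions are ring-opening cross-metathesis and ring-opening insertion metathesis of cyclooctene with acrylates and enones, cross-metathesis of ortho-substituted styrenes with alkenes, and cross-metathesis degradation of polyoctenamer by chain-transfer alkenes; new is the placing of two different caps on unsubstituted cyclooctene in one flask. No ring is closed and no stereocentre is formed, and the alkene geometries (E expected at both) are erased in step 6. The selectivity needed is one enone cap and one styryl cap on a single C8 unit, which is secured by keeping 4 limiting against excess 8 so that few units meet two enones, by adding 7 only after 4 has gone so that no direct enone–styrene coupling can occur, and by the reversibility of every C=C bond that is not an enone. The carbonate of 7 ties up the ortho oxygen lone pair and so avoids a dormant five-membered O-to-Ru chelate, and the quinone intercepts Ru–H species that would migrate the alkenes and shorten the tether.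

Step 6
Reactants: 10 benzyl 2-{(1E,9E)-11-oxo-11-[2,4,6-tris(benzyloxy)phenyl]undeca-1,9-dien-1-yl}phenyl carbonate
Product: 11 11-(2-hydroxyphenyl)-1-(2,4,6-trihydroxyphenyl)undecan-1-one (CNP0295227.0)
Conditions: H2 (1 atm), 10% Pd/C, EtOAc–MeOH (1:1), rt
Reagents that add atoms: none
Why: Heterogeneous catalytic hydrogenation with hydrogenolysis: the two disubstituted alkenes are saturated, the three benzyl ethers and the benzyl carbonate lose toluene (the carbonate also CO2), and the C1 ketone should persist because it is flanked by two ortho substituents and, once these are free OH groups, is a hydrogen-bonded vinylogous acid carbonyl, as in the standard chalcone to dihydrochalcone reduction.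

Compound list
1 | 2',4',6'-trihydroxyacetophenone | CC(=O)c1c(O)cc(O)cc1O | starting material
2 | 1-[2,4,6-tris(benzyloxy)phenyl]ethan-1-one | CC(=O)c1c(OCc2ccccc2)cc(OCc2ccccc2)cc1OCc1ccccc1 | intermediate
3 | 3-(diisopropylamino)-1-[2,4,6-tris(benzyloxy)phenyl]propan-1-one (Mannich base, not isolated) | CC(C)N(CCC(=O)c1c(OCc2ccccc2)cc(OCc2ccccc2)cc1OCc1ccccc1)C(C)C | intermediate
4 | 1-[2,4,6-tris(benzyloxy)phenyl]prop-2-en-1-one | C=CC(=O)c1c(OCc2ccccc2)cc(OCc2ccccc2)cc1OCc1ccccc1 | intermediate
5 | salicylaldehyde | O=Cc1ccccc1O | starting material
6 | 2-vinylphenol | C=Cc1ccccc1O | intermediate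
7 | benzyl 2-vinylphenyl carbonate | C=Cc1ccccc1OC(=O)OCc1ccccc1 | intermediate
8 | cis-cyclooctene | C1CCC/C=C\CC1 | starting material
9 | (2E)-1-[2,4,6-tris(benzyloxy)phenyl]undeca-2,10-dien-1-one (not isolated; present together with homologues that carry further octenylene units) | C=CCCCCCC/C=C/C(=O)c1c(OCc2ccccc2)cc(OCc2ccccc2)cc1OCc1ccccc1 | intermediate
10 | benzyl 2-{(1E,9E)-11-oxo-11-[2,4,6-tris(benzyloxy)phenyl]undeca-1,9-dien-1-yl}phenyl carbonate | O=C(/C=C/CCCCCC/C=C/c1ccccc1OC(=O)OCc1ccccc1)c1c(OCc2ccccc2)cc(OCc2ccccc2)cc1OCc1ccccc1 | intermediate
11 | 11-(2-hydroxyphenyl)-1-(2,4,6-trihydroxyphenyl)undecan-1-one | O=C(CCCCCCCCCCc1ccccc1O)c1c(O)cc(O)cc1O | target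

Total step count: 6
Longest linear sequence: 4 steps (1, 2, 5, 6)

Steps most likely to fail

1. **Step 5.**
   - What may go wrong: the two termini may not be differentiated well enough. One C8 unit may be capped twice by the enone, and the styrene may cut the oligo-octenylene backbone incompletely. Alkene migration with loss of CH2 units, or slow turnover of the ortho-substituted benzylidene, is also possible.
   - Fallback: known chemistry only, setting out from 5 and 4 and coming back at 11. It forms C10=C11 by olefination instead of metathesis.
   - Salicylaldehyde 5 is O-benzylated (BnBr, K2CO3, DMF) to 2-(benzyloxy)benzaldehyde F1. Commercial 9-bromonon-1-ene and PPh3 (MeCN, reflux) give (non-8-en-1-yl)triphenylphosphonium bromide F2.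
   - Wittig olefination of F1 with F2 and NaN(SiMe3)2 in THF should give 1-(benzyloxy)-2-[(1Z)-deca-1,9-dien-1-yl]benzene F3.
   - The terminal vinyl group of F3 (a type 1 alkene) then undergoes ordinary cross-metathesis with the type 2 enone 4 under RuCl2(H2IMes)(=CH-C6H4-2-OiPr). This forms C2=C3 and gives (2E,10Z)-11-[2-(benzyloxy)phenyl]-1-[2,4,6-tris(benzyloxy)phenyl]undeca-2,10-dien-1-one F4.
   - Hydrogenation of F4 under the conditions of step 6 gives 11.

2. **Step 2.**
   - What may go wrong: the vinyl ketone may polymerise or take up amine during the long reflux, or the Mannich condensation may stall at the hindered ketone.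
   - Fallback: it sets out from 2 and comes back at 4. The thermal one-pot process is replaced by a stepwise ionic sequence with a storable precursor.
   - Compound 2 is treated with LiN(SiMe3)2 (THF, −78 °C) and then with Eschenmoser's salt, (Me2N=CH2)I, to give 3-(dimethylamino)-1-[2,4,6-tris(benzyloxy)phenyl]propan-1-one F5.
   - MeI in Et2O quaternises F5 to trimethyl{3-oxo-3-[2,4,6-tris(benzyloxy)phenyl]propyl}ammonium iodide F6.
   - Shaking F6 with aqueous NaHCO3 and CH2Cl2 at room temperature releases 4 by Hofmann-type elimination just before it is needed in step 5.

3. **Step 1.**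
   - What may go wrong: the electron-rich ring may be C-benzylated in competition, and alkylation may stall at a hydrogen-bonded ortho hydroxyl.
   - Fallback: it sets out from 1 and comes back at 2, and the last ether is made without a free phenoxide.
   - Mild partial benzylation (BnBr, 2.1 equiv, K2CO3, acetone, reflux) stops at the crystalline 1-[2,4-bis(benzyloxy)-6-hydroxyphenyl]ethan-1-one F7.
   - The remaining chelated OH of F7 is then etherified under Mitsunobu conditions (BnOH, PPh3, DIAD, THF) to give 2.

Further compounds
F1 | step 5 | 2-(benzyloxy)benzaldehyde | O=Cc1ccccc1OCc1ccccc1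
F2 | step 5 | (non-8-en-1-yl)triphenylphosphonium bromide | C=CCCCCCCC[P+](c1ccccc1)(c1ccccc1)c1ccccc1.[Br-]
F3 | step 5 | 1-(benzyloxy)-2-[(1Z)-deca-1,9-dien-1-yl]benzene | C=CCCCCCC/C=C\c1ccccc1OCc1ccccc1
F4 | step 5 | (2E,10Z)-11-[2-(benzyloxy)phenyl]-1-[2,4,6-tris(benzyloxy)phenyl]undeca-2,10-dien-1-one | O=C(/C=C/CCCCCC/C=C\c1ccccc1OCc1ccccc1)c1c(OCc2ccccc2)cc(OCc2ccccc2)cc1OCc1ccccc1
F5 | step 2 | 3-(dimethylamino)-1-[2,4,6-tris(benzyloxy)phenyl]propan-1-one | CN(C)CCC(=O)c1c(OCc2ccccc2)cc(OCc2ccccc2)cc1OCc1ccccc1
F6 | step 2 | trimethyl{3-oxo-3-[2,4,6-tris(benzyloxy)phenyl]propyl}ammonium iodide | C[N+](C)(C)CCC(=O)c1c(OCc2ccccc2)cc(OCc2ccccc2)cc1OCc1ccccc1.[I-]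
F7 | step 1 | 1-[2,4-bis(benzyloxy)-6-hydroxyphenyl]ethan-1-one | CC(=O)c1c(O)cc(OCc2ccccc2)cc1OCc1ccccc1
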